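The runs are simulated with constants of no real substance; scatter was added.

| setting | eta | alpha | gamma | flask |
|---|---|---|---|---|
| free monomer | 0.20 mM (fed, over 12 s) | 0.20 mM (fed, over 12 s) | 0.10 mM (fed, over 12 s) | 0.20 mM (fed, over 12 s) |
| initiator | 1 µM | 4 µM | 2 µM | 2.0 µM |
| remark | run made earlier; the fed solution adds 0.20 times the starting volume | run made earlier; the fed solution adds 0.20 times the starting volume | run made earlier; the fed solution adds 0.20 times the starting volume | the fed solution adds 0.20 times the starting volume |
| time |  |  |  | 1.0 h |

- eta (time / min: monomer in chains / %, free monomer / %): 10.0: 78, 22; 20.0: 79, 15; 30.0: 86, 17; 40.0: 86, 12; 50.0: 82, 11; 60.0: 85, 15; 80.0: 87, 10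
- alpha (time / min: monomer in chains / %, free monomer / %): 10.0: 85, 15; 20.0: 85, 14; 30.0: 85, 17; 40.0: 83, 12; 50.0: 86, 16; 60.0: 85, 16; 80.0: 82, 14
- gamma (time / min: monomer in chains / %, free monomer / %): 6.00: 60, 40; 10.0: 67, 28; 20.0: 69, 31; 40.0: 67, 29; 80.0: 68, 30

(standard deviation of a reading: 2 percentage points)

- average number of monomer units in a chain (chains begun, living or dead) at 1.0 h
- part of the free monomer that has reacted at 1.0 h

- every charge counts on the volume at the start, and the solution that is fed holds the whole dose
- the average divides the monomer in chains by the number of chains begun, living and dead together
- the earlier runs do not show the number of chains; that part of a forecast is a guess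

In a one-step world free monomer goes into chains and nothing comes back, so its curve runs down to zero, but the gamma run's did not. From 10.0 min on, its free monomer held at 29.5% of the charge, which is 0.0295 mM per starting volume. I called this amount the floor, the free monomer that stays beside the chains: the equilibrium monomer concentration. For a charge above the floor, the part left is then the floor over that charge. For the flask this gave 14.8% left, so 85.2% reacted. Counting one chain per initiator, I got a dp of 85.2, which was a guess, since the runs show no chains.

The weak link was the floor itself, read from one run. The alpha run had twice the charge of the gamma run. The floor asked 14.8% left there, and its readings averaged 14.9%. The gamma run, with the flask's initiator, was level by 10.0 min, earlier than the flask's 1.0 h.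

The forecast gave 85% and a dp of 85, and its ground ran: “A fixed residual concentration, independent of charge and initiator, points to a monomer–polymer equilibrium”.

The flask gave 85.0% reacted and a dp of 107.

    free monomer + initiator → living end + monomer in chains (k = 330 /M/s)
    free monomer + living end → monomer in chains + living end, rate k2*[living end]*[free monomer] (k = 6000 /M/s)
    initiator → spent initiator (k = 0.0100 /s)
    2 free monomer → self-condensation product (k = 0.0530 /M/s)
    monomer in chains + living end → free monomer + living end, rate k5*[living end] as long as [monomer in chains] is above zero (k = 0.150 /s)

The part reacted agreed with the forecast, and the dp parted from it: at 1.00 h the flask's initiator stood at 0%, with 20.5% of the charge as spent initiator beside the living end. The neighbouring flask is the same flask with 0.050 mM of free monomer charged. There the floor over the charge gave 59.0% left. At 1.00 h the neighbouring flask held 59.9% of its charge as free monomer.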